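Ring B is disconnected at C6–C7 and C8–C9. The key step exploits the C7 oxygen next to the C8 exocyclic methylene (C17) of ring B, which together are a Morita–Baylis–Hillman-type α-methylene ketone, that is, an acryloyl unit: a C6 alkylzinc on ring A is acylated by acryloyl chloride (C6–C7), and the resulting vinyl ketone closes ring B by a phosphine-mediated Rauhut–Currier addition of C8 to a C9 enoate (C8–C9), setting C9 in the same flask. The precursor is a monocyclic ring A iodide carrying the C4 and C10 quaternary centers and a C10 acrylate arm; that arm later becomes the diene side chain.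

Key step: step 10

Remark on numbering: labdane numbers (C1–C20) are used for every carbon that ends up in the target; monocyclic intermediates are also named as cyclohexanes.
Assumption: the facial sense of the valine-ester enamine alkylation in step 2 depends on the donor additive; the additive is chosen so that the (S)-keto ester 5 results.

Step 1
Reactants: 1 methyl 2-oxocyclohexane-1-carboxylate; 2 D-valine tert-butyl ester
Product: 3 methyl 2-{[(2R)-1-tert-butoxy-3-methyl-1-oxobutan-2-yl]amino}cyclohex-1-ene-1-carboxylate
Conditions: BF3·OEt2 (cat.), PhH, reflux, Dean–Stark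
Reagents that add atoms: D-valine tert-butyl ester (2), CC(C)[C@@H](N)C(=O)OC(C)(C)C
Why: Acid-catalysed condensation of the ketone with the primary amine gives the conjugated, hydrogen-bonded enaminoester (enamine formation) that carries the chiral auxiliary; no ring stereocenter is formed yet.

Step 2
Reactants: 3 enaminoester
Product: 5 methyl (S)-1-methyl-2-oxocyclohexane-1-carboxylate, via methylated imine 4 (not isolated)
Conditions: LDA, PhMe, −78 °C; HMPA, MeI, −78 → −20 °C; aq. citric acid, 25 °C
Reagents that add atoms: iodomethane, CI; water, O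
Why: The chelated lithio-enamine is methylated at the α-carbon on the face left open by the valine ester chelate (auxiliary-controlled enamine alkylation), which sets the quaternary center (labdane C4) as S, and mild acid hydrolysis of the imine releases the keto ester and the auxiliary.

Step 3
Reactants: 5 methyl (S)-1-methyl-2-oxocyclohexane-1-carboxylate
Product: 6 methyl (1S)-1,3-dimethyl-2-oxocyclohexane-1-carboxylate (C3 epimers)
Conditions: LDA, THF, −78 °C; MeI, −78 → 0 °C
Reagents that add atoms: iodomethane, CI
Why: Kinetic enolate formation can occur only at C3 because C1 is quaternary, and the enolate is C-methylated (enolate alkylation); the C3 configuration is irrelevant because this carbon is made planar again in step 4.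

Step 4
Reactants: 6 methyl (1S)-1,3-dimethyl-2-oxocyclohexane-1-carboxylate
Product: 7 methyl (S)-2-(allyloxycarbonyloxy)-1,3-dimethylcyclohex-2-ene-1-carboxylate
Conditions: NaHMDS, THF, −78 → −20 °C; allyl chloroformate, −78 °C
Reagents that add atoms: allyl chloroformate, C=CCOC(Cl)=O
Why: The only enolisable position gives the tetrasubstituted sodium enolate, which the hard chloroformate traps on oxygen (enolate O-acylation) to give the allyl enol carbonate needed for the Tsuji reaction.

Step 5
Reactants: 7 allyl enol carbonate
Product: 8 methyl (1S,3R)-3-allyl-1,3-dimethyl-2-oxocyclohexane-1-carboxylate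
Conditions: Pd2(dba)3 (2.5 mol %), (R)-t-BuPHOX (6 mol %), THF, 25 °C
Reagents that add atoms: none
Why: Ionisation and loss of CO2 give an allylpalladium enolate that recombines at C3 under control of the phosphinooxazoline ligand (decarboxylative asymmetric Tsuji allylation), which sets the second quaternary center (labdane C10) as R with the two methyl groups trans, largely independently of the remote C1 center.

Step 6
Reactants: 8 methyl (1S,3R)-3-allyl-1,3-dimethyl-2-oxocyclohexane-1-carboxylate
Product: 9 methyl (1S,3R)-3-allyl-1,3-dimethyl-2-methylidenecyclohexane-1-carboxylate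
Conditions: Tebbe reagent Cp2Ti(μ-Cl)(μ-CH2)AlMe2, pyridine (cat.), THF/PhMe, −40 → 0 °C
Reagents that add atoms: Tebbe reagent, C[Al-]1(C)C[Ti](C2C=CC=C2)(C2C=CC=C2)[Cl+]1
Why: The titanium methylidene released from the Tebbe reagent methylenates the non-enolisable ketone by [2+2] cycloaddition and cycloreversion (carbonyl methylenation), a process that tolerates two flanking quaternary carbons and at low temperature spares the hindered ester; no stereocenter is formed.

Step 7
Reactants: 9 methyl (1S,3R)-3-allyl-1,3-dimethyl-2-methylidenecyclohexane-1-carboxylate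
Product: 10 methyl (1S,3R)-1,3-dimethyl-2-methylidene-3-[(E)-prop-1-enyl]cyclohexane-1-carboxylate
Conditions: RuHCl(CO)(PPh3)3 (5 mol %), PhMe, 80 °C
Reagents that add atoms: none
Why: Ruthenium hydride addition and β-hydride elimination move the terminal double bond by one position to the more stable (E)-propenyl group (alkene isomerisation), while the exocyclic methylene cannot migrate because both of its allylic carbons are quaternary.

Step 8
Reactants: 10 methyl (1S,3R)-1,3-dimethyl-2-methylidene-3-[(E)-prop-1-enyl]cyclohexane-1-carboxylate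
Product: 11 methyl (1S,3R)-3-[(E)-3-methoxy-3-oxoprop-1-enyl]-1,3-dimethyl-2-methylidenecyclohexane-1-carboxylate
Conditions: methyl acrylate (10 equiv), second-generation Hoveyda–Grubbs catalyst (5 mol %), PhMe, 80 °C
Reagents that add atoms: methyl acrylate, C=CC(=O)OC
Why: Cross-metathesis of the propenyl group with excess acrylate gives the (E)-enoate (C9=C11–C12) with loss of propene, the exocyclic 1,1-disubstituted alkene between two quaternary carbons being too hindered to take part.

Step 9
Reactants: 11 methyl (1S,3R)-3-[(E)-3-methoxy-3-oxoprop-1-enyl]-1,3-dimethyl-2-methylidenecyclohexane-1-carboxylate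
Product: 13 methyl (1S,2R,3R)-2-(iodomethyl)-3-[(E)-3-methoxy-3-oxoprop-1-enyl]-1,3-dimethylcyclohexane-1-carboxylate, via B-alkyl-9-BBN adduct 12 (not isolated)
Conditions: 9-BBN, THF, 65 °C; then I2, NaOMe, MeOH, 0 → 25 °C
Reagents that add atoms: iodine, II
Why: Syn anti-Markovnikov hydroboration puts boron on C6 and hydrogen on C5 from the α-face, opposite to the syn-axial C4 ester and C10 methyl of the reacting chair, which sets C5 (H trans to the C10 methyl), and base-promoted iodinolysis of the primary C–B bond then gives the iodide.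

Step 10
Reactants: 13 methyl (1S,2R,3R)-2-(iodomethyl)-3-[(E)-3-methoxy-3-oxoprop-1-enyl]-1,3-dimethylcyclohexane-1-carboxylate; 14 acryloyl chloride
Product: 17 dimethyl 7-oxo-13,14,15,16-tetranorlabd-8(17)-ene-12,19-dioate, via alkylzinc iodide 15 (not isolated), via vinyl ketone 16 (not isolated)
Conditions: Zn dust, LiCl, THF, 40 °C; Pd(PPh3)4 (5 mol %), acryloyl chloride, 0 → 25 °C; then PBu3, t-BuOH, THF (0.02 M), 40 °C
Reagents that add atoms: acryloyl chloride (14), C=CC(Cl)=O
Why: Zinc inserts into the primary C6–I bond (both esters are tolerated) and palladium-catalysed Negishi acylation of the alkylzinc with acryloyl chloride forms C6–C7; PBu3 then adds to C17 of the vinyl ketone, the phosphonium enolate attacks C9 of the enoate to form C8–C9, and proton transfer with β-elimination of the phosphine restores the C8=C17 methylene. The closest known reaction types are the Negishi acylation of functionalised alkylzinc halides and the intramolecular Rauhut–Currier cycloisomerisation of enone–enoates. Ring B closes in the 6-exo-trig mode (Michael addition of the C7–C8 enolate) through a chair in which the C5 and C10 arms are both equatorial, so the trans ring fusion already fixed by C5 and C10 is kept. The new stereocenter C9 is controlled by the C10 quaternary center: the CH2CO2Me group takes the equatorial β-position, and the reversible Michael step lets this more stable arrangement prevail. The step needs the phosphine to add to the unsubstituted vinyl ketone and not to the enoate, which the hindered β-substituted enoate secures, and high dilution disfavours dimerisation of the vinyl ketone.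

Step 11
Reactants: 17 dimethyl 7-oxo-13,14,15,16-tetranorlabd-8(17)-ene-12,19-dioate
Product: 18 dimethyl 7α-hydroxy-13,14,15,16-tetranorlabd-8(17)-ene-12,19-dioate
Conditions: (S)-2-methyl-CBS-oxazaborolidine (20 mol %), catecholborane, PhMe, −78 °C
Reagents that add atoms: none
Why: In this Corey–Bakshi–Shibata reduction the catalyst-bound borane delivers hydride 1,2 to the ketone from the β-face (equatorial attack, the alkenyl side acting as the large group), which should give the axial 7α-alcohol (7R) under catalyst control without conjugate reduction.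

Step 12
Reactants: 18 dimethyl 7α-hydroxy-13,14,15,16-tetranorlabd-8(17)-ene-12,19-dioate
Product: 19 methyl 7α-hydroxy-12-oxo-13,14,15,16-tetranorlabd-8(17)-en-19-oate
Conditions: i-Bu2AlH (2.2 equiv), CH2Cl2, −78 °C; Rochelle salt
Reagents that add atoms: none
Why: After deprotonation of the alcohol the unhindered C12 ester is reduced only to the aldehyde through the aluminium hemiacetal that is stable at −78 °C (partial ester reduction), while the axial neopentyl C19 ester is too hindered to react.

Step 13
Reactants: 19 methyl 7α-hydroxy-12-oxo-13,14,15,16-tetranorlabd-8(17)-en-19-oate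
Product: 20 methyl 7α-hydroxy-14-oxo-15-norlabda-8(17),12E-dien-19-oate
Conditions: Ph3P=C(CH3)CHO, PhMe, 90 °C
Reagents that add atoms: 2-(triphenylphosphoranylidene)propanal, CC(C=O)=P(c1ccccc1)(c1ccccc1)c1ccccc1
Why: Wittig reaction of the stabilised formyl ylide with the aliphatic aldehyde gives the trisubstituted enal with the 12E geometry, the favoured outcome for stabilised ylides.

Step 14
Reactants: 20 methyl 7α-hydroxy-14-oxo-15-norlabda-8(17),12E-dien-19-oate
Product: 21 methyl 7α-hydroxylabda-8(17),12E,14-trien-19-oate
Conditions: Ph3PCH3Br, KHMDS, THF, 0 °C; then 20, −78 → 25 °C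
Reagents that add atoms: methyltriphenylphosphonium bromide, C[P+](c1ccccc1)(c1ccccc1)c1ccccc1.[Br-]
Why: Wittig methylenation of the enal carbonyl completes the 12E,14-diene without touching the existing double bonds, one extra equivalent of ylide being consumed by the free hydroxyl.

Step 15
Reactants: 21 methyl 7α-hydroxylabda-8(17),12E,14-trien-19-oate
Product: 22 7α-hydroxylabda-8(17),12E,14-trien-19-oic acid
Conditions: NaSEt, DMF, 100 °C; then cold 1 M HCl
Reagents that add atoms: none
Why: The thiolate cleaves the hindered axial methyl ester by SN2 attack at the methyl carbon and not at the shielded carbonyl (nucleophilic ester dealkylation), which leaves the diene and the allylic alcohol untouched.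

Step 16
Reactants: 22 7α-hydroxylabda-8(17),12E,14-trien-19-oic acid
Product: 24 7α-acetoxylabda-8(17),12E,14-trien-19-oic acid (target), via mixed anhydride 23 (not isolated)
Conditions: Ac2O, pyridine, DMAP (cat.), CH2Cl2, 25 °C; then H2O/THF, NaHCO3, mild acid work-up
Reagents that add atoms: acetic anhydride, CC(=O)OC(C)=O
Why: DMAP-catalysed acetylation acylates the axial allylic 7α-hydroxyl with retention at C7, and the mixed anhydride formed at the hindered C19 carboxyl is hydrolysed back to the free acid on aqueous work-up.

Compound list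
1 | methyl 2-oxocyclohexane-1-carboxylate | COC(=O)C1CCCCC1=O | starting material
2 | D-valine tert-butyl ester | CC(C)[C@@H](N)C(=O)OC(C)(C)C | starting material
3 | methyl 2-{[(2R)-1-tert-butoxy-3-methyl-1-oxobutan-2-yl]amino}cyclohex-1-ene-1-carboxylate | COC(=O)C1=C(N[C@H](C(C)C)C(=O)OC(C)(C)C)CCCC1 | intermediate
4 | methyl (1S)-2-{[(2R)-1-tert-butoxy-3-methyl-1-oxobutan-2-yl]imino}-1-methylcyclohexane-1-carboxylate | COC(=O)[C@@]1(C)CCCCC1=N[C@H](C(C)C)C(=O)OC(C)(C)C | intermediate (not isolated)
5 | methyl (S)-1-methyl-2-oxocyclohexane-1-carboxylate | O=C1CCCC[C@]1(C)C(=O)OC | intermediate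
6 | methyl (1S)-1,3-dimethyl-2-oxocyclohexane-1-carboxylate (C3 epimers) | O=C1C(C)CCC[C@]1(C)C(=O)OC | intermediate
7 | methyl (S)-2-(allyloxycarbonyloxy)-1,3-dimethylcyclohex-2-ene-1-carboxylate | C=CCOC(=O)OC1=C(C)CCC[C@]1(C)C(=O)OC | intermediate
8 | methyl (1S,3R)-3-allyl-1,3-dimethyl-2-oxocyclohexane-1-carboxylate | O=C1[C@](CC=C)(C)CCC[C@]1(C)C(=O)OC | intermediate
9 | methyl (1S,3R)-3-allyl-1,3-dimethyl-2-methylidenecyclohexane-1-carboxylate | C=C1[C@](CC=C)(C)CCC[C@]1(C)C(=O)OC | intermediate
10 | methyl (1S,3R)-1,3-dimethyl-2-methylidene-3-[(E)-prop-1-enyl]cyclohexane-1-carboxylate | C=C1[C@](/C=C/C)(C)CCC[C@]1(C)C(=O)OC | intermediate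
11 | methyl (1S,3R)-3-[(E)-3-methoxy-3-oxoprop-1-enyl]-1,3-dimethyl-2-methylidenecyclohexane-1-carboxylate | C=C1[C@](/C=C/C(=O)OC)(C)CCC[C@]1(C)C(=O)OC | intermediate
12 | B-alkyl-9-BBN adduct of 11 (boron on C6, H on C5 α) | C1CC2CCCC(C1)B2C[C@@H]1[C@](/C=C/C(=O)OC)(C)CCC[C@]1(C)C(=O)OC | intermediate (not isolated)
13 | methyl (1S,2R,3R)-2-(iodomethyl)-3-[(E)-3-methoxy-3-oxoprop-1-enyl]-1,3-dimethylcyclohexane-1-carboxylate | IC[C@@H]1[C@](/C=C/C(=O)OC)(C)CCC[C@]1(C)C(=O)OC | intermediate
14 | acryloyl chloride | C=CC(Cl)=O | starting material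
15 | alkylzinc iodide from 13 (Zn on C6) | I[Zn]C[C@@H]1[C@](/C=C/C(=O)OC)(C)CCC[C@]1(C)C(=O)OC | intermediate (not isolated)
16 | methyl (1S,2R,3R)-3-[(E)-3-methoxy-3-oxoprop-1-enyl]-1,3-dimethyl-2-(2-oxobut-3-enyl)cyclohexane-1-carboxylate | C=CC(=O)C[C@@H]1[C@](/C=C/C(=O)OC)(C)CCC[C@]1(C)C(=O)OC | intermediate (not isolated)
17 | dimethyl 7-oxo-13,14,15,16-tetranorlabd-8(17)-ene-12,19-dioate (trans-decalin; 4α-Me, 4β-CO2Me, 5α-H, 9β-CH2CO2Me, 10β-Me) | COC(=O)C[C@H]1C(=C)C(=O)C[C@@H]2[C@]1(C)CCC[C@]2(C)C(=O)OC | intermediate
18 | dimethyl 7α-hydroxy-13,14,15,16-tetranorlabd-8(17)-ene-12,19-dioate | COC(=O)C[C@H]1C(=C)[C@H](O)C[C@@H]2[C@]1(C)CCC[C@]2(C)C(=O)OC | intermediate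
19 | methyl 7α-hydroxy-12-oxo-13,14,15,16-tetranorlabd-8(17)-en-19-oate | O=CC[C@H]1C(=C)[C@H](O)C[C@@H]2[C@]1(C)CCC[C@]2(C)C(=O)OC | intermediate
20 | methyl 7α-hydroxy-14-oxo-15-norlabda-8(17),12E-dien-19-oate | O=C/C(C)=C/C[C@H]1C(=C)[C@H](O)C[C@@H]2[C@]1(C)CCC[C@]2(C)C(=O)OC | intermediate
21 | methyl 7α-hydroxylabda-8(17),12E,14-trien-19-oate | C=C/C(C)=C/C[C@H]1C(=C)[C@H](O)C[C@@H]2[C@]1(C)CCC[C@]2(C)C(=O)OC | intermediate
22 | 7α-hydroxylabda-8(17),12E,14-trien-19-oic acid | C=C/C(C)=C/C[C@H]1C(=C)[C@H](O)C[C@@H]2[C@]1(C)CCC[C@]2(C)C(=O)O | intermediate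
23 | acetic 7α-acetoxylabda-8(17),12E,14-trien-19-oic anhydride | C=C/C(C)=C/C[C@H]1C(=C)[C@H](OC(C)=O)C[C@@H]2[C@]1(C)CCC[C@]2(C)C(=O)OC(C)=O | intermediate (not isolated)
24 | (4S,5R,7R,9R,10R)-7α-acetoxylabda-8(17),12E,14-trien-19-oic acid | C=C/C(C)=C/C[C@H]1C(=C)[C@H](OC(C)=O)C[C@@H]2[C@]1(C)CCC[C@]2(C)C(=O)O | target

Total step count: 16. Longest linear sequence: 16 steps (from 1).

Steps most likely to fail

Step 10 (key step). The phosphonium enolate may add too slowly to the hindered C9, which is attached to the quaternary C10, so that the vinyl ketone oligomerises or the cyclisation stalls. Fallback, a radical annulation that still forms both bonds in one operation: setting out from 13, Bu3SnH (slow addition) and AIBN in PhH at 80 °C with excess propynal let the C6 radical add to the alkyne terminus, and the resulting α-formylvinyl radical closes ring B by 6-exo attack on C9 to give the bicyclic enal dimethyl 17-oxo-13,14,15,16-tetranorlabd-7-ene-12,19-dioate F1. Nucleophilic epoxidation (H2O2, NaOH, MeOH, 0 °C) from the less hindered α-face gives the 7α,8α-epoxy aldehyde F2, and Wharton transposition (N2H4·H2O, AcOH, MeOH) moves the oxygen to C7 and creates the C8=C17 methylene, which comes back to the route at 18 (step 11 is then not needed).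

Step 9. Facial selectivity of the hydroboration at C5 may be poor, because the monocyclic ring can react through either chair. Fallback, selection by ring constraint instead of kinetic face control: setting out from 11, hydroboration with 9-BBN and buffered perborate oxidation give the primary alcohols methyl (1S,3R)-2-(hydroxymethyl)-3-[(E)-3-methoxy-3-oxoprop-1-enyl]-1,3-dimethylcyclohexane-1-carboxylate F3 as C5 epimers. Acid-catalysed lactonisation (CSA, PhMe, 80 °C) can engage only the epimer whose hydroxymethyl is cis to the C19 ester, so the cis-fused γ-lactone F4 is separated from the unreacted epimer. Iodotrimethylsilane (TMSCl, NaI, MeCN, 60 °C) opens the lactone at the primary C6 to the iodo acid F5, and TMSCHN2 (MeOH/PhH) re-forms the methyl ester, which comes back to the route at 13.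

Step 6. Methylenation of the ketone flanked by two quaternary carbons may be slow, and the titanium carbene may then attack the ester. Fallback, nucleophilic addition and elimination instead of a metal carbene: setting out from 8, Me3SiCH2Li with CeCl3 (THF, −78 °C) adds to the ketone to give the β-hydroxysilane methyl (1S,3R)-3-allyl-2-hydroxy-1,3-dimethyl-2-[(trimethylsilyl)methyl]cyclohexane-1-carboxylate F6, and acid-induced Peterson elimination (H2SO4 cat., THF) comes back to the route at 9.

Further compounds
F1 | step 10 | dimethyl 17-oxo-13,14,15,16-tetranorlabd-7-ene-12,19-dioate | COC(=O)C[C@H]1C(C=O)=CC[C@@H]2[C@]1(C)CCC[C@]2(C)C(=O)OC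
F2 | step 10 | dimethyl 7α,8α-epoxy-17-oxo-13,14,15,16-tetranorlabdane-12,19-dioate | COC(=O)C[C@H]1[C@]3(C=O)O[C@@H]3C[C@@H]2[C@]1(C)CCC[C@]2(C)C(=O)OC
F3 | step 9 | methyl (1S,3R)-2-(hydroxymethyl)-3-[(E)-3-methoxy-3-oxoprop-1-enyl]-1,3-dimethylcyclohexane-1-carboxylate (C2 epimers) | OCC1[C@](/C=C/C(=O)OC)(C)CCC[C@]1(C)C(=O)OC
F4 | step 9 | cis-fused γ-lactone (C19 carbonyl joined through oxygen to C6) bearing the C10 (E)-acrylate arm | O=C1OC[C@@H]2[C@](/C=C/C(=O)OC)(C)CCC[C@]12C
F5 | step 9 | (1S,2R,3R)-2-(iodomethyl)-3-[(E)-3-methoxy-3-oxoprop-1-enyl]-1,3-dimethylcyclohexane-1-carboxylic acid | IC[C@@H]1[C@](/C=C/C(=O)OC)(C)CCC[C@]1(C)C(=O)O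
F6 | step 6 | methyl (1S,3R)-3-allyl-2-hydroxy-1,3-dimethyl-2-[(trimethylsilyl)methyl]cyclohexane-1-carboxylate | C[Si](C)(C)CC1(O)[C@](CC=C)(C)CCC[C@]1(C)C(=O)OC
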